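**Remark (assumption):** the enantiomer of the Diels–Alder catalyst in step 1 is the one that delivers (S)-3; both catalyst enantiomers are available.

## Retrosynthetic overview

1. The target is cut at the ester into allylic alcohol 14 and a caffeoyl unit (malonic half-ester, then Knoevenagel–Doebner condensation); 14 comes from hydroxy ketone 13 by methylenation.
2. The cyclopentane (C1 = quaternary carbon, C2 = methylidene carbon, C3–C5 = CH2) is closed at C4–C5 by ring-closing metathesis of keto diene 11. The enabling feature is that C2 stays a ketone until the end, so an allyl group on it (C3, C4) and a 1-propenyl group on C1 (C5) form a 1,6-diene whose closure touches no stereocentre.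
3. Diene 11 arises by opening bicyclic δ-lactone 10 (a 2-oxabicyclo[3.3.1]nonenone) with an allyl nucleophile. This temporary lactone ring links the cyclohexene C–O carbon to the future C2 and makes the two faces of the α-carbon (future C1) different, so methylation followed by allylation builds the second quaternary centre next to the first under substrate control.
4. Lactone 7 comes from acid 5 by iodolactonisation and elimination, which relays the ring quaternary centre to the carbinol centre; 5 comes from aldehyde 3, made by a catalytic asymmetric Diels–Alder reaction of isoprene and methacrolein (the only catalyst-set stereocentre).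
5. Ring order: cyclohexene (step 1), temporary lactone (step 4), cyclopentane (step 10).

Key step: step 10

## Route

Step 1
Reactants: 1 isoprene; 2 methacrolein
Product: 3 (S)-1,4-dimethylcyclohex-3-ene-1-carbaldehyde
Conditions: chiral oxazaborolidinium triflimide (10 mol%), CH2Cl2, −78 → −40 °C
Reagents that add atoms: none
Why: Catalytic asymmetric Diels–Alder reaction of an α-substituted acrolein, in which the 2-methyl diene gives the 1,4-("para") adduct and the chiral Lewis acid blocks one face of the coordinated enal, setting the ring quaternary carbon as (S).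

Step 2
Reactants: 3 (S)-1,4-dimethylcyclohex-3-ene-1-carbaldehyde
Product: 4 2-[(1S)-1,4-dimethylcyclohex-3-en-1-yl]acetonitrile
Conditions: TosMIC, t-BuOK, DME, −40 °C; then MeOH, reflux
Reagents that add atoms: p-toluenesulfonylmethyl isocyanide (TosMIC) Cc1ccc(cc1)S(=O)(=O)C[N+]#[C-]
Why: The van Leusen reductive cyanation should homologate the non-enolisable neopentyl aldehyde by one carbon without touching the adjacent quaternary stereocentre or the ring alkene.

Step 3
Reactants: 4 2-[(1S)-1,4-dimethylcyclohex-3-en-1-yl]acetonitrile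
Product: 5 2-[(1S)-1,4-dimethylcyclohex-3-en-1-yl]acetic acid
Conditions: KOH, ethylene glycol/H2O, 140 °C; then aq. HCl
Reagents that add atoms: water O; potassium hydroxide [K+].[OH-]
Why: Basic nitrile hydrolysis of a primary nitrile should proceed cleanly, since the molecule has no base-sensitive group and the stereocentre is not enolisable.

Step 4
Reactants: 5 2-[(1S)-1,4-dimethylcyclohex-3-en-1-yl]acetic acid
Product: 6 (1S,5S,8S)-8-iodo-5,8-dimethyl-2-oxabicyclo[3.3.1]nonan-3-one
Conditions: I2, NaHCO3, THF/H2O, 0 °C, dark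
Reagents that add atoms: iodine II
Why: Kinetic iodolactonisation in the 6-exo mode, in which the tether only allows the carboxylate to reach the alkene CH from the face bearing the acetic acid arm with iodine adding anti, so the C–O centre is set cis to the side chain (S) together with the transient tertiary iodide.

Step 5
Reactants: 6 (1S,5S,8S)-8-iodo-5,8-dimethyl-2-oxabicyclo[3.3.1]nonan-3-one
Product: 7 (1S,5S)-5,8-dimethyl-2-oxabicyclo[3.3.1]non-7-en-3-one
Conditions: DBU, toluene, 80 °C
Reagents that add atoms: none
Why: E2 dehydroiodination of the axial tertiary iodide should take the anti-periplanar ring hydrogen on the side away from oxygen (the C–O carbon has no anti-periplanar hydrogen), giving the trisubstituted ring alkene of the target.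

Step 6
Reactants: 7 (1S,5S)-5,8-dimethyl-2-oxabicyclo[3.3.1]non-7-en-3-one
Product: 8 (1S,4R,5S)-4,5,8-trimethyl-2-oxabicyclo[3.3.1]non-7-en-3-one
Conditions: LDA, THF, −78 °C; MeI, −78 → −20 °C
Reagents that add atoms: iodomethane CI
Why: Alkylation of the lactone lithium enolate with the smallest alkyl halide; the convex-face epimer is expected, but the configuration at this carbon is erased by re-enolisation in step 7.

Step 7
Reactants: 8 (1S,4R,5S)-4,5,8-trimethyl-2-oxabicyclo[3.3.1]non-7-en-3-one
Product: 9 (1S,4R,5S)-4,5,8-trimethyl-4-(prop-2-en-1-yl)-2-oxabicyclo[3.3.1]non-7-en-3-one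
Conditions: LDA, THF/DMPU, −78 °C; allyl bromide, −78 → 0 °C
Reagents that add atoms: allyl bromide C=CCBr
Why: Enolate alkylation in which the methyl-bearing enolate of the rigid bicycle is approached by allyl bromide from the convex face, anti to the ring CH2 that sits axial on the neighbouring bridgehead, so the allyl group ends up exo and the methyl endo, setting the second quaternary centre in the target's relative configuration.

Step 8
Reactants: 9 (1S,4R,5S)-4,5,8-trimethyl-4-(prop-2-en-1-yl)-2-oxabicyclo[3.3.1]non-7-en-3-one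
Product: 10 (1S,4R,5S)-4,5,8-trimethyl-4-[(1E)-prop-1-en-1-yl]-2-oxabicyclo[3.3.1]non-7-en-3-one
Conditions: RuHCl(CO)(PPh3)3 (5 mol%), toluene, 80 °C
Reagents that add atoms: none
Why: Ruthenium-hydride-catalysed allyl-to-propenyl isomerisation should act only on the terminal alkene (the trisubstituted ring alkene is inert) and stops at the propenyl stage because the neighbouring carbon is quaternary.

Step 9
Reactants: 10 (1S,4R,5S)-4,5,8-trimethyl-4-[(1E)-prop-1-en-1-yl]-2-oxabicyclo[3.3.1]non-7-en-3-one
Product: 11 (5R,6E)-5-[(1S,5S)-5-hydroxy-1,4-dimethylcyclohex-3-en-1-yl]-5-methylocta-1,6-dien-4-one (drawn as the open-chain tautomer)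
Conditions: allylMgBr (1.2 equiv), THF, −78 °C; aq. NH4Cl
Reagents that add atoms: allylmagnesium bromide C=CC[Mg]Br
Why: Grignard addition to a non-enolisable, hindered lactone should stop at the magnesium hemiketal at low temperature and give the β,γ-unsaturated ketone on mild work-up, freeing the ring hydroxyl with its configuration unchanged.

Step 10
Reactants: 11 (5R,6E)-5-[(1S,5S)-5-hydroxy-1,4-dimethylcyclohex-3-en-1-yl]-5-methylocta-1,6-dien-4-one
Product: 12 (2R)-2-[(1S,5S)-5-hydroxy-1,4-dimethylcyclohex-3-en-1-yl]-2-methylcyclopent-3-en-1-one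
Conditions: Hoveyda–Grubbs II (5 mol%), 1,4-benzoquinone (10 mol%), CH2Cl2, 40 °C
Reagents that add atoms: none
Why: Ring-closing olefin metathesis: the ruthenium alkylidene should load at the terminal allyl alkene, undergo [2+2] with the propenyl alkene on the quaternary carbon, and cyclorevert with loss of propene. The closest known reaction type is cyclopentene formation by metathesis of 1,6-dienes that carry an alkene directly on a quaternary carbon flanked by a second quaternary carbon. The five-membered ring is closed by joining the two alkene CH carbons as a cis ring alkene, driven by loss of volatile propene. No new stereocentre is formed and the adjacent quaternary centre cannot epimerise. The step needs chemoselectivity among three alkenes and no migration of the β,γ-double bond into conjugation with the ketone. The trisubstituted ring alkene is too hindered to engage, the conditions are base-free, and benzoquinone suppresses ruthenium-hydride isomerisation; the free hydroxyl is tolerated.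

Step 11
Reactants: 12 (2R)-2-[(1S,5S)-5-hydroxy-1,4-dimethylcyclohex-3-en-1-yl]-2-methylcyclopent-3-en-1-one
Product: 13 (2R)-2-[(1S,5S)-5-hydroxy-1,4-dimethylcyclohex-3-en-1-yl]-2-methylcyclopentan-1-one
Conditions: H2 (1 atm), RhCl(PPh3)3 (10 mol%), benzene, rt
Reagents that add atoms: none
Why: Homogeneous hydrogenation with Wilkinson's catalyst should reduce the cis-disubstituted cyclopentene much faster than the trisubstituted cyclohexene and leave the ketone and allylic alcohol untouched.

Step 12
Reactants: 13 (2R)-2-[(1S,5S)-5-hydroxy-1,4-dimethylcyclohex-3-en-1-yl]-2-methylcyclopentan-1-one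
Product: 14 (1S,5S)-2,5-dimethyl-5-[(1S)-1-methyl-2-methylidenecyclopentyl]cyclohex-2-en-1-ol
Conditions: Ph3PCH3Br (4 equiv), KOt-Bu (4 equiv), toluene, 90 °C
Reagents that add atoms: methyltriphenylphosphonium bromide C[P+](c1ccccc1)(c1ccccc1)c1ccccc1.[Br-]
Why: Wittig methylenation with excess ylide at elevated temperature is the usual way to convert a 2,2-disubstituted cyclopentanone of this type into the exocyclic alkene; the hydroxyl is only deprotonated and returns on work-up.

Step 13
Reactants: 14 (1S,5S)-2,5-dimethyl-5-[(1S)-1-methyl-2-methylidenecyclopentyl]cyclohex-2-en-1-ol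
Product: 15 3-{[(1S,5S)-2,5-dimethyl-5-[(1S)-1-methyl-2-methylidenecyclopentyl]cyclohex-2-en-1-yl]oxy}-3-oxopropanoic acid
Conditions: Meldrum's acid (1.2 equiv), toluene, 100 °C
Reagents that add atoms: Meldrum's acid CC1(C)OC(=O)CC(=O)O1
Why: Ring-opening acylation of the secondary alcohol by Meldrum's acid gives the malonic half-ester under neutral conditions, with the C–O bond of the allylic carbinol (and so its configuration) untouched.

Step 14
Reactants: 15 3-{[(1S,5S)-2,5-dimethyl-5-[(1S)-1-methyl-2-methylidenecyclopentyl]cyclohex-2-en-1-yl]oxy}-3-oxopropanoic acid; 16 3,4-dihydroxybenzaldehyde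
Product: 18 (1S,5S)-2,5-dimethyl-5-[(1S)-1-methyl-2-methylidenecyclopentyl]cyclohex-2-en-1-yl (2E)-3-(3,4-dihydroxyphenyl)prop-2-enoate, via arylidene malonic half-ester 17 (not isolated)
Conditions: pyridine, piperidine (cat.), 50 °C, Ar
Reagents that add atoms: none
Why: Knoevenagel–Doebner condensation, in which the arylidene malonate decarboxylates in pyridine to the (E)-cinnamate, so the free catechol needs no protection.

## Compound list

1 | isoprene (2-methylbuta-1,3-diene) | C=CC(C)=C | starting material
2 | methacrolein (2-methylprop-2-enal) | C=C(C)C=O | starting material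
3 | (S)-1,4-dimethylcyclohex-3-ene-1-carbaldehyde | O=C[C@@]1(C)CCC(C)=CC1 | intermediate
4 | 2-[(1S)-1,4-dimethylcyclohex-3-en-1-yl]acetonitrile | N#CC[C@@]1(C)CCC(C)=CC1 | intermediate
5 | 2-[(1S)-1,4-dimethylcyclohex-3-en-1-yl]acetic acid | OC(=O)C[C@@]1(C)CCC(C)=CC1 | intermediate
6 | (1S,5S,8S)-8-iodo-5,8-dimethyl-2-oxabicyclo[3.3.1]nonan-3-one | O=C1C[C@@]2(C)CC[C@](C)(I)[C@@H](O1)C2 | intermediate
7 | (1S,5S)-5,8-dimethyl-2-oxabicyclo[3.3.1]non-7-en-3-one | O=C1C[C@@]2(C)CC=C(C)[C@@H](O1)C2 | intermediate
8 | (1S,4R,5S)-4,5,8-trimethyl-2-oxabicyclo[3.3.1]non-7-en-3-one (expected major epimer) | O=C1[C@H](C)[C@@]2(C)CC=C(C)[C@@H](O1)C2 | intermediate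
9 | (1S,4R,5S)-4,5,8-trimethyl-4-(prop-2-en-1-yl)-2-oxabicyclo[3.3.1]non-7-en-3-one | O=C1[C@](C)(CC=C)[C@@]2(C)CC=C(C)[C@@H](O1)C2 | intermediate
10 | (1S,4R,5S)-4,5,8-trimethyl-4-[(1E)-prop-1-en-1-yl]-2-oxabicyclo[3.3.1]non-7-en-3-one | O=C1[C@](C)(/C=C/C)[C@@]2(C)CC=C(C)[C@@H](O1)C2 | intermediate
11 | (5R,6E)-5-[(1S,5S)-5-hydroxy-1,4-dimethylcyclohex-3-en-1-yl]-5-methylocta-1,6-dien-4-one | C=CCC(=O)[C@](C)(/C=C/C)[C@@]1(C)CC=C(C)[C@@H](O)C1 | intermediate
12 | (2R)-2-[(1S,5S)-5-hydroxy-1,4-dimethylcyclohex-3-en-1-yl]-2-methylcyclopent-3-en-1-one | O=C1CC=C[C@]1(C)[C@@]1(C)CC=C(C)[C@@H](O)C1 | intermediate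
13 | (2R)-2-[(1S,5S)-5-hydroxy-1,4-dimethylcyclohex-3-en-1-yl]-2-methylcyclopentan-1-one | O=C1CCC[C@]1(C)[C@@]1(C)CC=C(C)[C@@H](O)C1 | intermediate
14 | (1S,5S)-2,5-dimethyl-5-[(1S)-1-methyl-2-methylidenecyclopentyl]cyclohex-2-en-1-ol | C=C1CCC[C@]1(C)[C@@]1(C)CC=C(C)[C@@H](O)C1 | intermediate
15 | 3-{[(1S,5S)-2,5-dimethyl-5-[(1S)-1-methyl-2-methylidenecyclopentyl]cyclohex-2-en-1-yl]oxy}-3-oxopropanoic acid | C=C1CCC[C@]1(C)[C@@]1(C)CC=C(C)[C@@H](OC(=O)CC(=O)O)C1 | intermediate
16 | 3,4-dihydroxybenzaldehyde | O=Cc1ccc(O)c(O)c1 | starting material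
17 | 2-[(3,4-dihydroxyphenyl)methylidene]propanedioic acid mono-ester of alcohol 14 (arylidene malonic half-ester) | C=C1CCC[C@]1(C)[C@@]1(C)CC=C(C)[C@@H](OC(=O)C(=Cc2ccc(O)c(O)c2)C(=O)O)C1 | intermediate
18 | (1S,5S)-2,5-dimethyl-5-[(1S)-1-methyl-2-methylidenecyclopentyl]cyclohex-2-en-1-yl (2E)-3-(3,4-dihydroxyphenyl)prop-2-enoate | C=C1CCC[C@]1(C)[C@@]1(C)CC=C(C)[C@@H](OC(=O)/C=C/c2ccc(O)c(O)c2)C1 | target

## Summary and fallbacks

Total step count: 14. Longest linear sequence: 14 steps (1 and 2 to 18).

**Step 7** is the most likely to fail. C-alkylation of a fully substituted enolate flanked by a quaternary bridgehead may be slow, may give O-allylation, or may lose facial selectivity. The fallback sets out from 8. Its enolate would be trapped with monomeric formaldehyde, the smallest electrophile, on the same convex face, to give (1S,4S,5S)-4-(hydroxymethyl)-4,5,8-trimethyl-2-oxabicyclo[3.3.1]non-7-en-3-one F1. Dess–Martin oxidation should give the formyl lactone F2, and Ph3P=CH2 (the aldehyde reacts before the lactone) the vinyl lactone F3. Allylmagnesium bromide would open F3 to (3R)-3-[(1S,5S)-5-hydroxy-1,4-dimethylcyclohex-3-en-1-yl]-3-methylhepta-1,6-dien-4-one F4, and ring-closing metathesis of F4 under the step 10 conditions, with loss of ethene, comes back to the route at 12.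

**Step 9** is next. Over-addition of the very reactive allyl reagent to a tertiary carbinol, or base-induced migration of the new β,γ-double bond into conjugation, may erode the ketone. The fallback sets out from 10, which would be opened with MeNHOMe·HCl and i-PrMgCl (or Me3Al) to the hydroxy Weinreb amide (2R,3E)-2-[(1S,5S)-5-hydroxy-1,4-dimethylcyclohex-3-en-1-yl]-N-methoxy-N,2-dimethylpent-3-enamide F5. Its chelated tetrahedral intermediate should hold excess allylmagnesium bromide at the ketone stage, and work-up comes back to the route at 11.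

**Step 12** is third. Methylenation of a ketone flanked by vicinal quaternary carbons may stall through enolisation or through trapping of the carbonyl by the neighbouring alkoxide. The fallback sets out from 13: Me3SiCH2Li with CeCl3 should add to the carbonyl to give the β-hydroxysilane (1RS,2R)-2-[(1S,5S)-5-hydroxy-1,4-dimethylcyclohex-3-en-1-yl]-2-methyl-1-[(trimethylsilyl)methyl]cyclopentan-1-ol F6, and Peterson elimination with KH in THF comes back to the route at 14.

Further compounds
F1 | step 7 | (1S,4S,5S)-4-(hydroxymethyl)-4,5,8-trimethyl-2-oxabicyclo[3.3.1]non-7-en-3-one | O=C1[C@](C)(CO)[C@@]2(C)CC=C(C)[C@@H](O1)C2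
F2 | step 7 | (1S,4S,5S)-4,5,8-trimethyl-3-oxo-2-oxabicyclo[3.3.1]non-7-ene-4-carbaldehyde | O=C1[C@](C)(C=O)[C@@]2(C)CC=C(C)[C@@H](O1)C2
F3 | step 7 | (1S,4R,5S)-4-ethenyl-4,5,8-trimethyl-2-oxabicyclo[3.3.1]non-7-en-3-one | O=C1[C@](C)(C=C)[C@@]2(C)CC=C(C)[C@@H](O1)C2
F4 | step 7 | (3R)-3-[(1S,5S)-5-hydroxy-1,4-dimethylcyclohex-3-en-1-yl]-3-methylhepta-1,6-dien-4-one | C=CCC(=O)[C@](C)(C=C)[C@@]1(C)CC=C(C)[C@@H](O)C1
F5 | step 9 | (2R,3E)-2-[(1S,5S)-5-hydroxy-1,4-dimethylcyclohex-3-en-1-yl]-N-methoxy-N,2-dimethylpent-3-enamide | CON(C)C(=O)[C@](C)(/C=C/C)[C@@]1(C)CC=C(C)[C@@H](O)C1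
F6 | step 12 | (1RS,2R)-2-[(1S,5S)-5-hydroxy-1,4-dimethylcyclohex-3-en-1-yl]-2-methyl-1-[(trimethylsilyl)methyl]cyclopentan-1-ol | C[Si](C)(C)CC1(O)CCC[C@]1(C)[C@@]1(C)CC=C(C)[C@@H](O)C1
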